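Readings and results are simulated with constants of no real substance; noise was put on by code.

**Early times.** At early times the starting material decays exponentially with a rate constant k, which the first reading of each run puts at 0.765 h⁻¹ for elm and 0.918 h⁻¹ for ash. Their ratio, 1.20, stands close to the root of the initiator ratio, 1.23.

| flask | starting material | reagent | initiator | remark | time |
|---|---|---|---|---|---|
| elm | 10 mM | 9 mM | 0.055 mM | run made earlier |  |
| ash | 10 mM | 9 mM | 0.083 mM | run made earlier |  |
| flask | 10 mM | 9.00 mM | 0.11 mM |  | 4.0 h |

| run | time / h | side product / % | starting material / % | target / % | chain carrier / % |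
|---|---|---|---|---|---|
| elm | 0.417 | 2.9 | 72.7 | 24.4 | 0 |
| elm | 0.667 | 4.4 | 61.2 | 36.1 | 0 |
| elm | 0.833 | 4.9 | 53.4 | 41.1 | 0 |
| elm | 1.33 | 8.8 | 38.1 | 54.2 | 0 |
| elm | 2.00 | 12.6 | 22.8 | 63.4 | 0.1 |
| elm | 3.00 | 16.7 | 11.4 | 70.3 | 0.1 |
| elm | 5.00 | 20.6 | 2.0 | 76.2 | 0 |
| ash | 0.667 | 3.4 | 54.2 | 42.5 | 0 |
| ash | 1.33 | 10.2 | 29.4 | 60.4 | 0 |
| ash | 2.00 | 13.3 | 17.3 | 69.8 | 0.3 |
| ash | 3.00 | 16.4 | 8.0 | 75.1 | 0 |
| ash | 4.00 | 18.7 | 3.7 | 78.3 | 0 |
| ash | 5.00 | 17.7 | 0.7 | 79.0 | 0.1 |

(each reading ± 0.5 percentage points)

- percentages count the starting material that a species holds: one ended chains A or side product counts as two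
- steps under discussion: initiator -> 2 initiating radical; reagent + chain carrier -> target + initiating radical; 2 initiating radical -> ended chains B; 2 chain carrier -> ended chains A; target -> over-reaction product; starting material + target -> side product; starting material + initiating radical -> chain carrier

- the largest share of what was charged as starting material, at 4.0 h belongs to (target / starting material / chain carrier / side product)
- the largest share itself, whichever of these holds it, in percent of the starting material charged

**The curve.** Scaling by that root gives the flask k = 1.06 h⁻¹. Target therefore rises at about k times the charge and crosses the starting material near its half-life, 0.656 h.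

**The ceiling.** Each target takes one reagent, and each side product holds one former target. So target plus half the side product stays below the reagent ceiling R, reagent charged over starting material charged 90.0%. Reagent is the limiting reagent, since the flask holds 9.00 mM against 10 mM. The excess, 10.0%, leaves as side product, each such unit carrying a target with it, and as ended chains A, which carry none. The knee comes as the starting material nears the excess, at about 2.18 h. Counting the whole excess as side product puts the level at R minus the excess, 80.0%; whatever leaves as ended chains A raises it.

**The forecast.** The forecast names target at 80.5%, a little above this level, and states: “Reagent at 90% caps target + side/2”.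

**The flask.** The flask gives target at 80.1%, with side product at 16.4%.

    initiator → 2 initiating radical (k = 0.190 h⁻¹)
    reagent + chain carrier → target + initiating radical (k = 99000 L mol⁻¹ s⁻¹)
    2 initiating radical → ended chains B (k = 1.20 × 10⁶ L mol⁻¹ s⁻¹)
    2 chain carrier → ended chains A (k = 4.20 × 10⁸ L mol⁻¹ s⁻¹)
    target → over-reaction product (k = 8.60 × 10⁻⁵ h⁻¹)
    starting material + target → side product (k = 19.0 L mol⁻¹ h⁻¹)
    starting material + initiating radical → chain carrier (k = 3.20 × 10⁷ L mol⁻¹ h⁻¹)

**Ceiling reused.** In the flask, reagent stands at 1.9% of its charge, and R on the spent reagent less the side product divided by two gives 80.1%. The neighbouring flask, with 3.6 mM of reagent, has R = 36.0%. Its reagent stands at 1.2% of its charge and its side product at 22.1%, so the same subtraction gives 24.5%. That neighbour ends with target at 24.5% and starting material at 52.2%.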